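## Structural features

The target is a diaryl ether built from two resorcinol-type rings. Ring A is the benzo ring of an isocoumarin (1H-isochromen-1-one) with a pentyl group on C3 and a free hydroxyl on C6. Ring B is a 2,4-dihydroxy-6-pentylbenzoic acid, an olivetolic acid unit. One oxygen joins C8 of ring A to C5' of ring B, so it lies peri to the lactone carbonyl on one side and between the C4' hydroxyl and the C6' pentyl chain on the other. There is no stereocentre, so every problem is one of regiochemistry and functional-group tolerance. The fragile groups are the beta-resorcylic acid of ring B (it loses carbon dioxide in hot or strongly acidic media), the enol lactone (it opens with hydroxide or alkoxide) and the electron-rich phenols. The real difficulty is the tri-ortho-substituted ether bond to a hindered, electron-rich ring B oxygen, formed so that the carbonyl carbon C1 ends on C8a beside it. The key step uses the fact that O–C8 and C1–C8a sit on neighbouring carbons of ring A, the pattern left by 1,2-difunctionalisation of an aryne across C8–C8a. The C4a substituent, an alkyne that later becomes C4 and C3, stands next to C8a, where it can bias the addition and then close the lactone.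

## Logic of the disconnections

20 to 19. The three O–CH3 bonds and the ester O–C(CH3)3 bond are cut, so that all acidic groups are masked until the end. The ring B carboxyl is carried as a tert-butyl ester and not as a methyl ester. A di-ortho-substituted methyl benzoate cannot be relied on to fall to a boron halide, and saponification would open the lactone. The forward step must remove four groups with one Lewis acid while the lactone, the diaryl ether and the carboxyl survive.

19 to 18. The lactone bond O2–C3 is cut, which turns the isocoumarin into a benzoic acid with an alkyne ortho to it. This removes a ring and leaves two simple ortho substituents. The forward step must close 6-endo on the pentyl-bearing alkyne carbon and not 5-exo.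

18 to 8, 14 and 15. The ether bond O–C8 and the bond C8a–C1 are cut together. This is the strategic cut: it splits the molecule into its two rings plus a one-carbon unit, and it forms the hindered ether without any metal-catalysed C–O coupling. The forward step needs an aryne across C8–C8a that takes up the oxygen of 14 at C8 and then 15 at C8a, in that regiochemical sense, under strictly aprotic conditions.

8 to 5 to 4. The C–Si bond and the O–S bond of 8 are cut. Silicon is brought in on oxygen in 5 and moved to carbon through the position held by bromine, so 4 needs only a bromine ortho to the hydroxyl. The forward steps must tolerate the internal alkyne next to a phenoxide.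

4 to 2 and 3, and 2 to 1. The aryl–alkynyl bond is cut to 3 and a ring A phenol with two different ortho halogens. With iodine at one ortho position and bromine at the other, only one site couples and the other is kept for the silyl shift, which avoids a statistical mono-coupling of a symmetric dihalide. Compound 2 comes from 1 by one halogenation at the only free position ortho to the hydroxyl.

14 to 12 to 10 to 9. The C5'–O bond of 14 is traced to the C–Br bond of 12, the carboxyl carbon of 12 to the second C–Br bond of 10, and both bromines to C–H bonds of 9. Because 10 is symmetric, exchange of either bromine gives the same aryllithium, so the positions of ester and oxygen on ring B are fixed by symmetry. The forward steps must stop after one exchange and must replace a di-ortho-substituted bromine by oxygen.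

## Other disconnections considered

Alternative 1: Ring B is cut at C1'–C6' and C2'–C3' and grown last from acyclic pieces. In the forward key step the anion of dimethyl malonate A3 adds to the pentyl-bearing carbon of the alpha-aryloxy enone A2, and the methyl ketone then condenses on one malonate ester. This gives the cyclohexane-1,3-dione A1, which is aromatised by oxidation.
- In its favour: this is the classical construction of 5-alkylresorcylates, so every step has close precedent, which is better than the chosen plan, whose key step has none. The ether oxygen is in place before ring B exists, so no aryne regiochemistry arises, also a point for the alternative. The ring B hydroxyls arrive free, so ring B needs no ether cleavage, again better.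
- Against it: A2 requires an 8-hydroxyisocoumarin, whose peri-chelated hydroxyl is a poor nucleophile, to be alkylated and then turned into an enone. The aryloxy group makes the enone a weaker and more hindered acceptor. The lactone must survive alkoxide in the annulation. The aryloxide may be lost during aromatisation. The methyl ester of the resulting resorcylate must then be hydrolysed without lactone opening or decarboxylation.
- Comparison: on mechanism it is the safer plan. On structure it puts the most base-sensitive group through the most basic step. On step economy it is linear and clearly longer than the ten steps proposed here.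

Alternative 2: Ring A is cut at C4a–C8a, C7–C8 and C5–C6, together with the lactone ring. In the forward key step Cp*RuCl(cod), a divalent ruthenium complex, joins the ester-tethered 1,7-diyne A5 with ethoxyethyne A6 to give the dihydroisocoumarin A4. Loss of methanol across C3–C4 would then give the isocoumarin.
- In its favour: ring A and the lactone ring form in one step with full atom economy, which is better than the chosen plan, where the lactone needs a separate step. The known meta preference of this catalyst class should place the ethoxy group on C6. The reaction class is established, an advantage in precedent.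
- Against it: A5 contains an aryloxy-propiolate, a push-pull ynol ether that is hard to make from a hindered phenol and sensitive to acid. Ester tethers prefer the conformation that holds the two alkynes apart. A6 is volatile and prone to self-trimerisation. Two stereocentres are made only to be destroyed, and the C6 ethyl ether and an elimination are added at the end.
- Comparison: on convergence it is the equal of the chosen plan (two fragments and a small third component in both). On structure and step economy it is worse, because both fragments need long preparation.

Alternative 3: Ring A is cut at C6–C7, C8–C8a and C5–C6. In the forward key step, photochemical Wolff rearrangement of the diazo keto ester A9 gives an ester-bearing vinylketene. This adds the aryl ethynyl ether A8 by [2+2] cycloaddition, four-electron ring opening and six-electron ring closure, giving the phenol A7 (Danheiser benzannulation).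
- In its favour: the polarity of the ynol ether fixes the regiochemistry completely, which is better than the aryne, whose regioselectivity rests on a moderate inductive bias. The C6 hydroxyl is formed free, also better. The benzannulation is a known reaction type.
- Against it: A8 must be made from a hindered ring B phenol in several steps. A9 is a cross-conjugated enyne diazo ketone of doubtful photochemical and thermal stability. A7 carries two methyl esters that must be told apart before lactonisation.
- Comparison: on mechanism and regiocontrol it is the stronger plan. On structure (two sensitive precursors) and on step economy it is weaker; the chosen route uses stable, easily made partners.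

Key step: step 8

Assumption: 2-bromo-4-methoxyphenol (1) and 1,3-dimethoxy-5-pentylbenzene (9) are treated as catalogue chemicals; all other compounds are made.

## Route

Step 1
Reactants: 1 2-bromo-4-methoxyphenol
Product: 2 2-bromo-6-iodo-4-methoxyphenol
Conditions: NIS (1.05 equiv), TsOH·H2O (10 mol%), MeCN, 0 °C to rt
Reagents that add atoms: N-iodosuccinimide, O=C1CCC(=O)N1I
Why: Electrophilic aromatic iodination; the free hydroxyl is the strongest director and its only open ortho position is C6, so iodine should enter there and leave two ortho halogens of different reactivity.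

Step 2
Reactants: 2 2-bromo-6-iodo-4-methoxyphenol; 3 1-heptyne
Product: 4 2-bromo-6-(hept-1-yn-1-yl)-4-methoxyphenol
Conditions: 3 (1.2 equiv), PdCl2(PPh3)2 (2 mol%), CuI (4 mol%), Et3N, THF, rt, argon
Reagents that add atoms: none
Why: Sonogashira coupling; zerovalent palladium inserts into C–I much faster than into C–Br at room temperature, so a single alkynylation is expected and the bromide is kept for the silyl shift. Room temperature limits 5-endo closure of the ortho-alkynylphenol to a benzofuran.

Step 3
Reactants: 4 2-bromo-6-(hept-1-yn-1-yl)-4-methoxyphenol
Product: 5 [2-bromo-6-(hept-1-yn-1-yl)-4-methoxyphenoxy]trimethylsilane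
Conditions: HMDS, THF, 70 °C; evaporate, use crude
Reagents that add atoms: hexamethyldisilazane, C[Si](C)(C)N[Si](C)(C)C
Why: O-silylation of a phenol by a disilazane with loss of ammonia; no salt is formed, so the moisture-sensitive silyl ether can be taken on after evaporation.

Step 4
Reactants: 5 [2-bromo-6-(hept-1-yn-1-yl)-4-methoxyphenoxy]trimethylsilane
Product: 8 2-(hept-1-yn-1-yl)-4-methoxy-6-(trimethylsilyl)phenyl trifluoromethanesulfonate, via aryllithium 6 (not isolated), via lithium phenoxide 7 (not isolated)
Conditions: n-BuLi (1.1 equiv), THF, −78 °C; then Tf2O (1.2 equiv), −78 °C to 0 °C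
Reagents that add atoms: trifluoromethanesulfonic anhydride, O=S(=O)(OS(=O)(=O)C(F)(F)F)C(F)(F)F
Why: Bromine–lithium exchange gives 6, whose 1,3-shift of silicon from oxygen to carbon (retro-Brook rearrangement) is driven by formation of phenoxide 7; O-sulfonylation then gives the ortho-silyl aryl triflate. The internal alkyne and the methyl ether are inert to n-BuLi at −78 °C.

Step 5
Reactants: 9 1,3-dimethoxy-5-pentylbenzene
Product: 10 2,4-dibromo-1,5-dimethoxy-3-pentylbenzene
Conditions: NBS (2.1 equiv), MeCN, 0 °C to rt
Reagents that add atoms: N-bromosuccinimide, O=C1CCC(=O)N1Br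
Why: Electrophilic aromatic bromination; each bromine should enter para to one methoxy group and ortho to the other, because the position between two methoxy groups is the least reactive one in 1,3-dimethoxyarenes. The product is symmetric.

Step 6
Reactants: 10 2,4-dibromo-1,5-dimethoxy-3-pentylbenzene
Product: 12 tert-butyl 3-bromo-4,6-dimethoxy-2-pentylbenzoate, via aryllithium 11 (not isolated)
Conditions: n-BuLi (1.0 equiv), THF, −78 °C; then transfer into Boc2O (1.5 equiv), THF, −78 °C to rt; NH4Cl aq
Reagents that add atoms: di-tert-butyl dicarbonate, CC(C)(C)OC(=O)OC(=O)OC(C)(C)C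
Why: Bromine–lithium exchange with one equivalent stops after one bromine, and since the two bromines are equivalent only one aryllithium can form; acylation of 11 by the dicarbonate gives the tert-butyl ester. The hindered ester resists a second addition.

Step 7
Reactants: 12 tert-butyl 3-bromo-4,6-dimethoxy-2-pentylbenzoate
Product: 14 tert-butyl 5-hydroxy-2,4-dimethoxy-6-pentylbenzoate, via pinacol boronate 13 (not isolated)
Conditions: B2pin2 (1.5 equiv), Pd(OAc)2 (3 mol%), SPhos (6 mol%), KOAc (3 equiv), dioxane, 100 °C; then 30% H2O2, NaOH aq, THF, 0 °C
Reagents that add atoms: bis(pinacolato)diboron, CC1(C)OB(OC1(C)C)B1OC(C)(C)C(C)(C)O1 (boron is held only in 13); hydrogen peroxide, OO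
Why: Miyaura borylation of the aryl bromide, with an electron-rich dialkylbiarylphosphine to handle the di-ortho-substituted C–Br bond, then oxidation of the C–B bond by hydroperoxide with 1,2-shift of the aryl group from boron to oxygen. The tert-butyl ester is inert to KOAc and to cold alkaline peroxide.

Step 8
Reactants: 14 tert-butyl 5-hydroxy-2,4-dimethoxy-6-pentylbenzoate; 8 2-(hept-1-yn-1-yl)-4-methoxy-6-(trimethylsilyl)phenyl trifluoromethanesulfonate; 15 carbon dioxide
Product: 18 2-[3-(tert-butoxycarbonyl)-4,6-dimethoxy-2-pentylphenoxy]-6-(hept-1-yn-1-yl)-4-methoxybenzoic acid, via potassium phenoxide 16 (not isolated), via alkynyl aryne 17 (not isolated)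
Conditions: 14 (1.0 equiv), KH (1.05 equiv), THF, 0 °C; then 18-crown-6 (3 equiv), KF (3 equiv), CO2 (1 atm), 8 (1.3 equiv) added over 4 h, 0 °C to rt; cold 0.5 M HCl
Reagents that add atoms: none
Why: Proposed new method: fluoride attacks the silicon of 8 and triflate leaves to give aryne 17; the crown-separated phenoxide 16 should add to the aryne carbon remote from the alkynyl group (future C8), and the potassium aryl anion so formed at C8a, finding no O–H or N–H proton in dry THF, should be captured by carbon dioxide (C8a–C1). The closest known reaction types are the fluoride-induced O-arylation of phenols with arynes from ortho-silyl aryl triflates and the three-component coupling of arynes, amines and carbon dioxide to anthranilic acids; a phenoxide as the nucleophile of the carboxylative version is the untested element. No ring is closed and no stereocentre is formed. The step needs regioselectivity in the addition: the sp-hybridised, inductively withdrawing C4a substituent distorts the aryne so that C8 is the more electrophilic carbon and the negative charge develops next to it at C8a, and the alkyne also screens C8a; the C6 methoxy group, para to C8a, pulls weakly the other way. It also needs chemoselectivity: 16 can only O-arylate because both ortho positions and the para position of its oxygen are substituted, the ring B ester is meta to that oxygen and out of reach of the C8a anion (no xanthone), and deprotonation with KH leaves no proton source to compete with carbon dioxide. Reversible carbonate formation between 16 and carbon dioxide lowers the phenoxide concentration without consuming it, which is why 8 is added slowly.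

Step 9
Reactants: 18 2-[3-(tert-butoxycarbonyl)-4,6-dimethoxy-2-pentylphenoxy]-6-(hept-1-yn-1-yl)-4-methoxybenzoic acid
Product: 19 tert-butyl 2,4-dimethoxy-5-[(6-methoxy-1-oxo-3-pentyl-1H-isochromen-8-yl)oxy]-6-pentylbenzoate
Conditions: AgOSO2CF3 (10 mol%), ClCH2CH2Cl, rt to 40 °C
Reagents that add atoms: none
Why: Silver-catalysed cycloisomerisation of an ortho-alkynylbenzoic acid; monovalent silver activates the alkyne and the carboxyl oxygen attacks the pentyl-bearing carbon in a 6-endo-dig closure, the usual course under acidic, base-free conditions, and protodemetalation then gives the isocoumarin. The tert-butyl ester and the aryl ethers are not touched by the catalytic Lewis acid.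

Step 10
Reactants: 19 tert-butyl 2,4-dimethoxy-5-[(6-methoxy-1-oxo-3-pentyl-1H-isochromen-8-yl)oxy]-6-pentylbenzoate
Product: 20 2,4-dihydroxy-5-[(6-hydroxy-1-oxo-3-pentyl-1H-isochromen-8-yl)oxy]-6-pentylbenzoic acid
Conditions: BBr3 (10 equiv), CH2Cl2, −78 °C to rt; ice-water
Reagents that add atoms: none
Why: Lewis-acid dealkylation; BBr3 binds each ether oxygen and bromide removes the methyl group by SN2, while the tert-butyl ester ionises to the acid, so all four protecting groups should fall in one operation. The diaryl ether and the lactone are not cleaved, and a cold quench limits decarboxylation of the resorcylic acid.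

## Compound list

1 | 2-bromo-4-methoxyphenol | COc1ccc(O)c(Br)c1 | starting material
2 | 2-bromo-6-iodo-4-methoxyphenol | COc1cc(Br)c(O)c(I)c1 | intermediate
3 | 1-heptyne | CCCCCC#C | starting material
4 | 2-bromo-6-(hept-1-yn-1-yl)-4-methoxyphenol | CCCCCC#Cc1cc(OC)cc(Br)c1O | intermediate
5 | [2-bromo-6-(hept-1-yn-1-yl)-4-methoxyphenoxy]trimethylsilane | CCCCCC#Cc1cc(OC)cc(Br)c1O[Si](C)(C)C | intermediate
6 | [3-(hept-1-yn-1-yl)-5-methoxy-2-(trimethylsilyloxy)phenyl]lithium | CCCCCC#Cc1cc(OC)cc([Li])c1O[Si](C)(C)C | intermediate
7 | lithium 2-(hept-1-yn-1-yl)-4-methoxy-6-(trimethylsilyl)phenoxide | CCCCCC#Cc1cc(OC)cc([Si](C)(C)C)c1[O-].[Li+] | intermediate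
8 | 2-(hept-1-yn-1-yl)-4-methoxy-6-(trimethylsilyl)phenyl trifluoromethanesulfonate | CCCCCC#Cc1cc(OC)cc([Si](C)(C)C)c1OS(=O)(=O)C(F)(F)F | intermediate
9 | 1,3-dimethoxy-5-pentylbenzene | CCCCCc1cc(OC)cc(OC)c1 | starting material
10 | 2,4-dibromo-1,5-dimethoxy-3-pentylbenzene | CCCCCc1c(Br)c(OC)cc(OC)c1Br | intermediate
11 | (3-bromo-4,6-dimethoxy-2-pentylphenyl)lithium | CCCCCc1c(Br)c(OC)cc(OC)c1[Li] | intermediate
12 | tert-butyl 3-bromo-4,6-dimethoxy-2-pentylbenzoate | CCCCCc1c(Br)c(OC)cc(OC)c1C(=O)OC(C)(C)C | intermediate
13 | tert-butyl 4,6-dimethoxy-2-pentyl-3-(4,4,5,5-tetramethyl-1,3,2-dioxaborolan-2-yl)benzoate | CCCCCc1c(B2OC(C)(C)C(C)(C)O2)c(OC)cc(OC)c1C(=O)OC(C)(C)C | intermediate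
14 | tert-butyl 5-hydroxy-2,4-dimethoxy-6-pentylbenzoate | CCCCCc1c(O)c(OC)cc(OC)c1C(=O)OC(C)(C)C | intermediate
15 | carbon dioxide | O=C=O | starting material
16 | potassium 3-(tert-butoxycarbonyl)-4,6-dimethoxy-2-pentylphenoxide | CCCCCc1c([O-])c(OC)cc(OC)c1C(=O)OC(C)(C)C.[K+] | intermediate
17 | 3-(hept-1-yn-1-yl)-5-methoxybenzyne (1-(hept-1-yn-1-yl)-3-methoxycyclohexa-1,3-dien-5-yne) | CCCCCC#CC1=CC(OC)=CC#C1 | intermediate
18 | 2-[3-(tert-butoxycarbonyl)-4,6-dimethoxy-2-pentylphenoxy]-6-(hept-1-yn-1-yl)-4-methoxybenzoic acid | CCCCCC#Cc1cc(OC)cc(Oc2c(CCCCC)c(C(=O)OC(C)(C)C)c(OC)cc2OC)c1C(=O)O | intermediate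
19 | tert-butyl 2,4-dimethoxy-5-[(6-methoxy-1-oxo-3-pentyl-1H-isochromen-8-yl)oxy]-6-pentylbenzoate | CCCCCc1cc2cc(OC)cc(Oc3c(CCCCC)c(C(=O)OC(C)(C)C)c(OC)cc3OC)c2c(=O)o1 | intermediate
20 | 2,4-dihydroxy-5-[(6-hydroxy-1-oxo-3-pentyl-1H-isochromen-8-yl)oxy]-6-pentylbenzoic acid | CCCCCc1cc2cc(O)cc(Oc3c(O)cc(O)c(C(=O)O)c3CCCCC)c2c(=O)o1 | target

## Step count and risks

Total step count: 10. Longest linear sequence: 7 steps (1, 2, 3, 4, 8, 9, 10); the ring B branch (5, 6, 7) joins at step 8.

Step 8 (key step, proposed new method). Three things may go wrong:
- The phenoxide may add at the wrong aryne carbon, because the inductive bias of the alkynyl group is moderate and the C6 methoxy group works against it.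
- The C8a anion may be protonated by traces of water before it meets carbon dioxide.
- The phenoxide may be held as its carbonate so that the aryne is consumed by other paths.

The fallback uses only known chemistry; it sets out from 14 and 3 and returns at 18. Commercial 1-bromo-3-fluoro-5-methoxybenzene F1 would be lithiated between the two halogens with LiN(iPr)2 at −78 °C and formylated with DMF to 2-bromo-6-fluoro-4-methoxybenzaldehyde F2. The phenoxide of 14 (K2CO3, DMF, 100 °C) would displace the fluoride ortho to the aldehyde by nucleophilic aromatic substitution, giving tert-butyl 5-(3-bromo-2-formyl-5-methoxyphenoxy)-2,4-dimethoxy-6-pentylbenzoate F3. Sonogashira coupling of the bromide with 3 (PdCl2(PPh3)2, CuI, Et3N, 60 °C) would give tert-butyl 5-[2-formyl-3-(hept-1-yn-1-yl)-5-methoxyphenoxy]-2,4-dimethoxy-6-pentylbenzoate F4. Pinnick oxidation (NaClO2, NaH2PO4, 2-methyl-2-butene, t-BuOH/water) would then give 18. Here the positions of oxygen and carbonyl are fixed by the building block and not by an aryne.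

Step 2. The free ortho-alkynylphenol may cyclise to a 2-pentylbenzofuran under the palladium and copper catalysts, and copper may homocouple the alkyne. The fallback sets out from 2 and returns at 4. Acetylation (Ac2O, pyridine) would give 2-bromo-6-iodo-4-methoxyphenyl acetate F5. Sonogashira coupling with 3 would give 2-bromo-6-(hept-1-yn-1-yl)-4-methoxyphenyl acetate F6, which cannot cyclise. Methanolysis (K2CO3, MeOH, 0 °C) would release 4.

Step 7. Oxidative addition of palladium into the electron-rich, di-ortho-substituted C–Br bond may be slow, so that protodebromination competes with borylation. The fallback sets out from 12 and returns at 14. n-BuLi would be added at −78 °C to a mixture of 12 and B(OiPr)3 in THF/toluene (in situ quench, so the aryllithium is trapped before it can attack the ester). Hydrolysis would give [3-(tert-butoxycarbonyl)-4,6-dimethoxy-2-pentylphenyl]boronic acid F7, and oxidation with H2O2 would give 14.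

Step 9. The carboxylate may close 5-exo onto the aryl-bound alkyne carbon and give an alkylidene phthalide instead of the isocoumarin. The fallback sets out from 18 and returns at 19. Methylation (CH3I, K2CO3, DMF) would give methyl 2-[3-(tert-butoxycarbonyl)-4,6-dimethoxy-2-pentylphenoxy]-6-(hept-1-yn-1-yl)-4-methoxybenzoate F8. Iodocyclisation with I2 in CH2Cl2, which for such esters follows the 6-endo path through an iodonium ion with loss of the methyl group, would give tert-butyl 5-[(4-iodo-6-methoxy-1-oxo-3-pentyl-1H-isochromen-8-yl)oxy]-2,4-dimethoxy-6-pentylbenzoate F9. Reductive deiodination (Pd(OAc)2, PPh3, HCO2Na, DMF, 60 °C) would then give 19.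

Step 10. The resorcylic acid of ring B may lose carbon dioxide by ipso-protonation in the acidic medium or during the quench, and the unchelated methyl ethers (C6 and C4') may cleave slowly. The fallback sets out from 19 and returns at 20. Demethylation with BBr3 would be followed by deliberate complete decarboxylation on warming, giving 8-(2,4-dihydroxy-6-pentylphenoxy)-6-hydroxy-3-pentyl-1H-isochromen-1-one F10. The carboxyl would then be put back by Kolbe–Schmitt-type ortho-carboxylation with methyl magnesium carbonate (CH3OMgOCO2CH3, DMF, 120 °C), the reagent that converts 5-pentylresorcinol into its 2,4-dihydroxy-6-pentylbenzoic acid. Cold acidification would reclose any opened lactone and give 20.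

## Further compounds

F1 | step 8 | 1-bromo-3-fluoro-5-methoxybenzene (purchased) | COc1cc(F)cc(Br)c1
F2 | step 8 | 2-bromo-6-fluoro-4-methoxybenzaldehyde | COc1cc(F)c(C=O)c(Br)c1
F3 | step 8 | tert-butyl 5-(3-bromo-2-formyl-5-methoxyphenoxy)-2,4-dimethoxy-6-pentylbenzoate | CCCCCc1c(Oc2cc(OC)cc(Br)c2C=O)c(OC)cc(OC)c1C(=O)OC(C)(C)C
F4 | step 8 | tert-butyl 5-[2-formyl-3-(hept-1-yn-1-yl)-5-methoxyphenoxy]-2,4-dimethoxy-6-pentylbenzoate | CCCCCC#Cc1cc(OC)cc(Oc2c(CCCCC)c(C(=O)OC(C)(C)C)c(OC)cc2OC)c1C=O
F5 | step 2 | 2-bromo-6-iodo-4-methoxyphenyl acetate | COc1cc(Br)c(OC(C)=O)c(I)c1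
F6 | step 2 | 2-bromo-6-(hept-1-yn-1-yl)-4-methoxyphenyl acetate | CCCCCC#Cc1cc(OC)cc(Br)c1OC(C)=O
F7 | step 7 | [3-(tert-butoxycarbonyl)-4,6-dimethoxy-2-pentylphenyl]boronic acid | CCCCCc1c(B(O)O)c(OC)cc(OC)c1C(=O)OC(C)(C)C
F8 | step 9 | methyl 2-[3-(tert-butoxycarbonyl)-4,6-dimethoxy-2-pentylphenoxy]-6-(hept-1-yn-1-yl)-4-methoxybenzoate | CCCCCC#Cc1cc(OC)cc(Oc2c(CCCCC)c(C(=O)OC(C)(C)C)c(OC)cc2OC)c1C(=O)OC
F9 | step 9 | tert-butyl 5-[(4-iodo-6-methoxy-1-oxo-3-pentyl-1H-isochromen-8-yl)oxy]-2,4-dimethoxy-6-pentylbenzoate | CCCCCc1oc(=O)c2c(Oc3c(CCCCC)c(C(=O)OC(C)(C)C)c(OC)cc3OC)cc(OC)cc2c1I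
F10 | step 10 | 8-(2,4-dihydroxy-6-pentylphenoxy)-6-hydroxy-3-pentyl-1H-isochromen-1-one | CCCCCc1cc2cc(O)cc(Oc3c(O)cc(O)cc3CCCCC)c2c(=O)o1
A1 | alternative 1 | methyl 5-[(6-methoxy-1-oxo-3-pentyl-1H-isochromen-8-yl)oxy]-2,4-dioxo-6-pentylcyclohexane-1-carboxylate (diastereomer mixture) | CCCCCC1C(Oc2cc(OC)cc3cc(CCCCC)oc(=O)c23)C(=O)CC(=O)C1C(=O)OC
A2 | alternative 1 | 3-[(6-methoxy-1-oxo-3-pentyl-1H-isochromen-8-yl)oxy]non-3-en-2-one (alkene geometry not fixed) | CCCCCC=C(Oc1cc(OC)cc2cc(CCCCC)oc(=O)c12)C(C)=O
A3 | alternative 1 | dimethyl malonate | COC(=O)CC(=O)OC
A4 | alternative 2 | methyl 5-[(6-ethoxy-4-methoxy-1-oxo-3-pentyl-3,4-dihydro-1H-isochromen-8-yl)oxy]-2,4-dimethoxy-6-pentylbenzoate (diastereomer mixture) | CCCCCC1OC(=O)c2c(Oc3c(CCCCC)c(C(=O)OC)c(OC)cc3OC)cc(OCC)cc2C1OC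
A5 | alternative 2 | 3-methoxynon-1-yn-4-yl 3-[3-(methoxycarbonyl)-4,6-dimethoxy-2-pentylphenoxy]prop-2-ynoate (diastereomer mixture) | C#CC(OC)C(CCCCC)OC(=O)C#COc1c(CCCCC)c(C(=O)OC)c(OC)cc1OC
A6 | alternative 2 | ethoxyethyne | CCOC#C
A7 | alternative 3 | methyl 2-[3-(methoxycarbonyl)-4,6-dimethoxy-2-pentylphenoxy]-6-(hept-1-yn-1-yl)-4-hydroxybenzoate | CCCCCC#Cc1cc(O)cc(Oc2c(CCCCC)c(C(=O)OC)c(OC)cc2OC)c1C(=O)OC
A8 | alternative 3 | methyl 5-(ethynyloxy)-2,4-dimethoxy-6-pentylbenzoate | C#COc1c(CCCCC)c(C(=O)OC)c(OC)cc1OC
A9 | alternative 3 | methyl 5-diazo-3-(hept-1-yn-1-yl)-4-oxopent-2-enoate (alkene geometry not fixed) | COC(=O)C=C(C#CCCCCC)C(=O)C=[N+]=[N-]
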